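**Plan**

1. Labdane numbering is used: ring A = C1–C5 and C10, ring B = C5–C10, C20 = methyl on C10, C17 = formyl carbon on C8, C11–C16 = side chain on C9.
2. Main cut: C1–C2 and C5–C10 together, by an intramolecular Diels–Alder reaction of an acyclic triene. This is possible because C2–C3(O)–C4(Me)–C5 of ring A is a masked 2-silyloxy-3-methyldiene, C1=C10 becomes the alkene of a 2-substituted acrolein once C20 is raised to CHO, and C6–C9 of ring B is a four-atom tether.
3. Other cuts: C17 aldehyde from C8=C17 (hydroboration, oxidation); C3–OH from the ketone; second C4 methyl from the enol ether left by the cycloaddition; C20 methyl from the formyl helper; C4=C5 by Wittig reaction; C1 from formaldehyde; (Z)-enoate from an alkynoate.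
4. Forward: (S)-limonene is lithiated at the isopropenyl methyl (C7) and extended by oxirane (C6, C5). Ozonolysis of the ring alkene frees the C10–C20 aldehyde arm and the C11–C13 ketone arm. The side chain is finished first, then enone, acrolein, cycloaddition (rings A and B together), and last the adjustments at C20, C4, C3 and C8.
5. Stereochemistry: C9 from (S)-limonene; C5 and C10 from the endo transition state with a chair tether and the C9 chain equatorial; C3 from axial hydride attack; C8 from hydroboration anti to C20; the (Z)-alkene from syn-carbocupration.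

Key step: step 10

Remark: the C8 formyl group is axial (cis to C20 and to the C9 chain) and is taken to be the less stable C8 epimer, so it is formed last under non-basic conditions. (S)-(−)-Limonene and ylide 13 are taken as commercial.

**Route**

Step 1
Reactants: 1 (S)-(−)-limonene
Product: 4 tert-butyldimethylsilyl ether of 4-[(1S)-4-methylcyclohex-3-en-1-yl]pent-4-en-1-ol, via allyllithium 2 (not isolated), via lithium alkoxide 3 (not isolated)
Conditions: n-BuLi, TMEDA, hexane, rt; oxirane, THF, −78 °C to rt; then TBSCl, rt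
Reagents that add atoms: oxirane (C1CO1); tert-butyldimethylsilyl chloride, TBSCl (CC(C)(C)[Si](C)(C)Cl)
Why: Allylic lithiation by the n-BuLi/TMEDA complex takes a proton from the isopropenyl methyl group without touching the ring stereocentre, the symmetrical 2-substituted allyllithium opens oxirane (epoxide alkylation; both allyl termini give the same product), and the alkoxide is silylated in the same flask.

Step 2
Reactants: 4 silyl ether
Product: 6 keto acetal (5S)-5-(5-silyloxypent-1-en-2-yl)-7,7-dimethoxyheptan-2-one, via keto aldehyde 5 (not isolated)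
Conditions: O3, CH2Cl2/MeOH, −78 °C (Sudan Red 7B end point); Me2S, −78 °C to rt; then HC(OMe)3, CeCl3·7H2O (cat.), rt
Reagents that add atoms: ozone (O=[O+][O-]); trimethyl orthoformate (COC(OC)OC)
Why: Ozone dosed to a dye end point should cleave the electron-richer trisubstituted ring alkene before the 1,1-disubstituted one (chemoselective ozonolysis with reductive work-up), and CeCl3-catalysed acetalisation then takes the aldehyde much faster than the methyl ketone; no stereocentre is formed or touched.

Step 3
Reactants: 6 keto acetal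
Product: 9 alkynoate methyl (6S)-10-silyloxy-6-(2,2-dimethoxyethyl)-7-methylidenedec-2-ynoate, via enol phosphate 7 (not isolated), via lithium acetylide 8 (not isolated)
Conditions: LDA (1.1 equiv), THF, −78 °C; ClP(O)(OEt)2, −78 °C to rt; LDA (2.3 equiv), −78 °C to rt; ClCO2Me, −78 °C
Reagents that add atoms: methyl chloroformate (COC(=O)Cl)
Why: Kinetic deprotonation at the methyl group gives the terminal enol phosphate, which eliminates with LDA to the lithium acetylide (ketone-to-alkyne conversion through an enol phosphate), and C-acylation by the chloroformate gives the alkynoate.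

Step 4
Reactants: 9 alkynoate
Product: 10 (Z)-enoate methyl (2Z,6S)-10-silyloxy-6-(2,2-dimethoxyethyl)-3-methyl-7-methylidenedec-2-enoate
Conditions: Me2CuLi (from MeLi and CuI), THF, −78 °C; sat. aq. NH4Cl, −78 °C
Reagents that add atoms: lithium dimethylcuprate ([Li+].C[Cu-]C)
Why: syn-Carbocupration of the alkynoate at low temperature and protonation of the alkenylcopper with retention put the new methyl group cis to H, so the ester is cis to the chain, which is the (Z)-trisubstituted enoate (conjugate addition of an organocuprate to an ynoate).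

Step 5
Reactants: 10 (Z)-enoate silyl ether
Product: 11 primary alcohol
Conditions: TBAF, THF, 0 °C to rt
Reagents that add atoms: none
Why: Fluoride cleaves the primary silyl ether (desilylation) and leaves the acetal, the enoate and the alkenes alone.

Step 6
Reactants: 11 primary alcohol
Product: 12 aldehyde (C5)
Conditions: TEMPO (2,2,6,6-tetramethylpiperidin-1-yloxyl, 10 mol%), PhI(OAc)2, CH2Cl2, rt
Reagents that add atoms: none
Why: Oxoammonium-mediated oxidation stops at the aldehyde and tolerates the acetal and the alkenes.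

Step 7
Reactants: 12 aldehyde; 13 3-(triphenylphosphoranylidene)butan-2-one
Product: 14 (E)-enone
Conditions: toluene, 90 °C
Reagents that add atoms: none
Why: The Wittig reaction of a stabilised α-branched ylide with an unhindered aldehyde should give the (E)-α-methyl enone selectively.

Step 8
Reactants: 14 enone acetal
Product: 15 aldehyde (C20)
Conditions: 2 M aq. HCl, THF, rt
Reagents that add atoms: water (O)
Why: Acid-catalysed acetal hydrolysis frees the aldehyde, enone and enoate are stable to dilute acid, and the stereocentre is β to the new carbonyl and cannot epimerise.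

Step 9
Reactants: 15 aldehyde
Product: 16 2-substituted acrolein
Conditions: 37% aq. CH2O (excess), pyrrolidine (10 mol%), propanoic acid (10 mol%), i-PrOH, 45 °C
Reagents that add atoms: formaldehyde (C=O)
Why: Amine-catalysed Mannich condensation with formaldehyde and elimination (α-methylenation of an aldehyde) installs C1 at the only aldehyde α-CH2, and the product has no enolisable hydrogen.

Step 10
Reactants: 16 2-substituted acrolein
Product: 18 cycloadduct with rings A and B, via silyl dienol ether 17 (not isolated)
Conditions: TBSOTf, Et3N, CH2Cl2, −78 to 0 °C; filtration through basic alumina (pentane); then toluene, 80 °C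
Reagents that add atoms: tert-butyldimethylsilyl trifluoromethanesulfonate, TBSOTf (CC(C)(C)[Si](C)(C)OS(=O)(=O)C(F)(F)F)
Why: Soft enolisation (silyl triflate, amine) converts the methyl enone into the cross-conjugated 2-silyloxy-3-methyldiene 17, and a concerted but asynchronous [4+2] cycloaddition with the tethered 2-substituted acrolein then forms C1–C2 and C5–C10 in one event, the nucleophilic diene terminus C2 bonding to the electrophilic β-carbon C1 (polarity-matched). The closest known reaction types are the type 1 intramolecular Diels–Alder reaction of 1,7,9-decatrienes to trans-fused octalins and the cycloaddition of 2-silyloxydienes to 2-alkylacroleins. Ring A closes as the new cyclohexene of the cycloaddition (its C3=C4 enol ether marks the place for the second C4 methyl), and ring B closes in the same event as the six-membered ring spanned by the four-atom tether C6–C9 (fused mode). The quaternary C10 and C5 are set relative to each other by the endo transition state (formyl over the diene, tether in a chair, (E)-diene), which gives the trans ring fusion, and both are set relative to C9 by the pseudo-equatorial position of the C9 chain in that chair. The step therefore needs regio-, endo and π-facial selectivity: the tether fixes the regiochemistry, the formyl helper on C20 favours endo, and the limonene-derived C9 centre chooses the face. The aldehyde has no enolisable hydrogen and so survives the silylation, and the side-chain enoate is too far away and too electron-poor to compete.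

Step 11
Reactants: 18 cycloadduct aldehyde
Product: 19 tosylhydrazone
Conditions: TsNHNH2, THF, 50 °C
Reagents that add atoms: 4-methylbenzenesulfonohydrazide (Cc1ccc(cc1)S(=O)(=O)NN)
Why: Hydrazone formation under neutral conditions takes the angular aldehyde while the tetrasubstituted silyl enol ether, which masks the C3 carbonyl, stays intact.

Step 12
Reactants: 19 tosylhydrazone
Product: 20 silyl enol ether with C20 methyl
Conditions: catecholborane, CHCl3, 0 °C to rt; then NaOAc·3H2O, reflux
Reagents that add atoms: none
Why: Hydride addition of catecholborane to C=N and acetate-induced loss of sulfinate and N2 from the resulting diazene reduce the formyl helper to the C20 methyl group (tosylhydrazone reduction, a mild Wolff–Kishner-type deoxygenation), with ester, alkenes and silyl enol ether inert.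

Step 13
Reactants: 20 silyl enol ether
Product: 21 4,4-dimethyl 3-ketone
Conditions: TBAF (dried, THF), MeI (excess), 4 Å molecular sieves, −40 °C to rt
Reagents that add atoms: iodomethane (CI)
Why: Fluoride unmasks the regiodefined C3–C4 enolate and C-methylation at C4 gives the gem-dimethyl ketone without any regiochemical choice (fluoride-mediated alkylation of a silyl enol ether); C4 is not a stereocentre.

Step 14
Reactants: 21 ketone
Product: 22 equatorial C3 alcohol
Conditions: NaBH4, MeOH, 0 °C
Reagents that add atoms: none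
Why: Hydride should attack the hindered ketone along the axial trajectory on the face away from the axial C4 and C10 methyl groups and give the equatorial alcohol (diastereoselective borohydride reduction); the enoate is not reduced.

Step 15
Reactants: 22 alcohol with exocyclic alkene
Product: 24 diol, via alkylborane 23 (not isolated)
Conditions: 9-BBN (3 equiv), THF, rt to 50 °C; then 30% H2O2, aq. NaOAc, 0 °C to rt
Reagents that add atoms: hydrogen peroxide (OO)
Why: The bulky borane should add to the exocyclic alkene from the face opposite the axial C20 methyl, so H arrives at C8 anti to C20 and the CH2B group becomes axial, cis to C20 and to the C9 chain (hydroboration, then oxidation with retention); the trisubstituted conjugated ester is not hydroborated.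

Step 16
Reactants: 24 diol
Product: 25 target CNP0188570.2
Conditions: TEMPO (10 mol%), PhI(OAc)2, CH2Cl2, 0 °C to rt
Reagents that add atoms: none
Why: Oxoammonium oxidation is selective for the primary over the hindered secondary alcohol and runs without base, so the axial aldehyde should not equilibrate at C8.

**Compound list**

1 | (S)-(−)-limonene, (4S)-1-methyl-4-(prop-1-en-2-yl)cyclohex-1-ene | CC1=CC[C@H](CC1)C(C)=C | starting material
2 | {2-[(1S)-4-methylcyclohex-3-en-1-yl]prop-2-en-1-yl}lithium | CC1=CC[C@H](CC1)C(=C)C[Li] | intermediate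
3 | lithium 4-[(1S)-4-methylcyclohex-3-en-1-yl]pent-4-en-1-olate | CC1=CC[C@H](CC1)C(=C)CCC[O-].[Li+] | intermediate
4 | tert-butyl(dimethyl)({4-[(1S)-4-methylcyclohex-3-en-1-yl]pent-4-en-1-yl}oxy)silane | CC1=CC[C@H](CC1)C(=C)CCCO[Si](C)(C)C(C)(C)C | intermediate
5 | (3S)-3-(5-{[tert-butyl(dimethyl)silyl]oxy}pent-1-en-2-yl)-6-oxoheptanal | CC(=O)CC[C@@H](CC=O)C(=C)CCCO[Si](C)(C)C(C)(C)C | intermediate
6 | (5S)-5-(5-{[tert-butyl(dimethyl)silyl]oxy}pent-1-en-2-yl)-7,7-dimethoxyheptan-2-one | CC(=O)CC[C@@H](CC(OC)OC)C(=C)CCCO[Si](C)(C)C(C)(C)C | intermediate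
7 | (5S)-5-(5-{[tert-butyl(dimethyl)silyl]oxy}pent-1-en-2-yl)-7,7-dimethoxyhept-1-en-2-yl diethyl phosphate | C=C(OP(=O)(OCC)OCC)CC[C@@H](CC(OC)OC)C(=C)CCCO[Si](C)(C)C(C)(C)C | intermediate
8 | [(5S)-5-(5-{[tert-butyl(dimethyl)silyl]oxy}pent-1-en-2-yl)-7,7-dimethoxyhept-1-yn-1-yl]lithium | [Li]C#CCC[C@@H](CC(OC)OC)C(=C)CCCO[Si](C)(C)C(C)(C)C | intermediate
9 | methyl (6S)-10-{[tert-butyl(dimethyl)silyl]oxy}-6-(2,2-dimethoxyethyl)-7-methylidenedec-2-ynoate | COC(=O)C#CCC[C@@H](CC(OC)OC)C(=C)CCCO[Si](C)(C)C(C)(C)C | intermediate
10 | methyl (2Z,6S)-10-{[tert-butyl(dimethyl)silyl]oxy}-6-(2,2-dimethoxyethyl)-3-methyl-7-methylidenedec-2-enoate | COC(=O)/C=C(/C)CC[C@@H](CC(OC)OC)C(=C)CCCO[Si](C)(C)C(C)(C)C | intermediate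
11 | methyl (2Z,6S)-6-(2,2-dimethoxyethyl)-10-hydroxy-3-methyl-7-methylidenedec-2-enoate | COC(=O)/C=C(/C)CC[C@@H](CC(OC)OC)C(=C)CCCO | intermediate
12 | methyl (2Z,6S)-6-(2,2-dimethoxyethyl)-3-methyl-7-methylidene-10-oxodec-2-enoate | COC(=O)/C=C(/C)CC[C@@H](CC(OC)OC)C(=C)CCC=O | intermediate
13 | 3-(triphenylphosphoranylidene)butan-2-one | CC(=O)C(C)=P(c1ccccc1)(c1ccccc1)c1ccccc1 | starting material
14 | methyl (2Z,6S,10E)-6-(2,2-dimethoxyethyl)-3,11-dimethyl-7-methylidene-12-oxotrideca-2,10-dienoate | COC(=O)/C=C(/C)CC[C@@H](CC(OC)OC)C(=C)CC/C=C(\C)C(C)=O | intermediate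
15 | methyl (2Z,6S,10E)-3,11-dimethyl-7-methylidene-12-oxo-6-(2-oxoethyl)trideca-2,10-dienoate | COC(=O)/C=C(/C)CC[C@@H](CC=O)C(=C)CC/C=C(\C)C(C)=O | intermediate
16 | methyl (2Z,6R,10E)-3,11-dimethyl-7-methylidene-12-oxo-6-(3-oxoprop-1-en-2-yl)trideca-2,10-dienoate | COC(=O)/C=C(/C)CC[C@@H](C(=C)C=O)C(=C)CC/C=C(\C)C(C)=O | intermediate
17 | methyl (2Z,6R,10E)-12-{[tert-butyl(dimethyl)silyl]oxy}-3,11-dimethyl-7-methylidene-6-(3-oxoprop-1-en-2-yl)trideca-2,10,12-trienoate | COC(=O)/C=C(/C)CC[C@@H](C(=C)C=O)C(=C)CC/C=C(\C)C(=C)O[Si](C)(C)C(C)(C)C | intermediate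
18 | methyl (2Z)-5-[(1R,4aR,8aR)-6-{[tert-butyl(dimethyl)silyl]oxy}-8a-formyl-5-methyl-2-methylidene-1,2,3,4,4a,7,8,8a-octahydronaphthalen-1-yl]-3-methylpent-2-enoate | COC(=O)/C=C(/C)CC[C@@H]1C(=C)CC[C@@H]2C(C)=C(O[Si](C)(C)C(C)(C)C)CC[C@@]12C=O | intermediate
19 | (E)-4-methylbenzenesulfonylhydrazone of 18, (1R,4aS,8aR) | COC(=O)/C=C(/C)CC[C@@H]1C(=C)CC[C@@H]2C(C)=C(O[Si](C)(C)C(C)(C)C)CC[C@@]12/C=N/NS(=O)(=O)c3ccc(C)cc3 | intermediate
20 | methyl (2Z)-5-[(1R,4aS,8aS)-6-{[tert-butyl(dimethyl)silyl]oxy}-5,8a-dimethyl-2-methylidene-1,2,3,4,4a,7,8,8a-octahydronaphthalen-1-yl]-3-methylpent-2-enoate | COC(=O)/C=C(/C)CC[C@@H]1C(=C)CC[C@@H]2C(C)=C(O[Si](C)(C)C(C)(C)C)CC[C@@]12C | intermediate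
21 | methyl (2Z)-3-methyl-5-[(1R,4aS,8aS)-5,5,8a-trimethyl-2-methylidene-6-oxodecahydronaphthalen-1-yl]pent-2-enoate | COC(=O)/C=C(/C)CC[C@@H]1C(=C)CC[C@@H]2C(C)(C)C(=O)CC[C@@]12C | intermediate
22 | methyl (2Z)-5-[(1R,4aS,6R,8aS)-6-hydroxy-5,5,8a-trimethyl-2-methylidenedecahydronaphthalen-1-yl]-3-methylpent-2-enoate | COC(=O)/C=C(/C)CC[C@@H]1C(=C)CC[C@@H]2C(C)(C)[C@H](O)CC[C@@]12C | intermediate
23 | methyl (2Z)-5-[(1R,2R,4aS,6R,8aS)-2-(9-borabicyclo[3.3.1]nonan-9-ylmethyl)-6-hydroxy-5,5,8a-trimethyldecahydronaphthalen-1-yl]-3-methylpent-2-enoate (the hydroxyl is reversibly borylated by excess reagent) | COC(=O)/C=C(/C)CC[C@@H]1[C@H](CB3C4CCCC3CCC4)CC[C@@H]2C(C)(C)[C@H](O)CC[C@@]12C | intermediate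
24 | methyl (2Z)-5-[(1R,2R,4aS,6R,8aS)-6-hydroxy-2-(hydroxymethyl)-5,5,8a-trimethyldecahydronaphthalen-1-yl]-3-methylpent-2-enoate | COC(=O)/C=C(/C)CC[C@@H]1[C@H](CO)CC[C@@H]2C(C)(C)[C@H](O)CC[C@@]12C | intermediate
25 | methyl (2Z)-5-[(1R,2R,4aS,6R,8aS)-2-formyl-6-hydroxy-5,5,8a-trimethyldecahydronaphthalen-1-yl]-3-methylpent-2-enoate | COC(=O)/C=C(/C)CC[C@@H]1[C@H](C=O)CC[C@@H]2C(C)(C)[C@H](O)CC[C@@]12C | target

**Totals and risks**

Total steps: 16. Longest linear sequence: 16 steps, from 1.

Steps most likely to fail:

Step 10. The C9 stereocentre may discriminate poorly between the two faces of the dienophile; the formyl-exo (cis-fused) mode or a carbonyl-ene reaction of the enal with the neighbouring exocyclic alkene may also compete. The fallback replaces substrate control by reagent control and sets out from 16. TIPSOTf/Et3N gives the isolable triisopropylsilyl dienol ether F1. F1 is cyclised at −78 °C in CH2Cl2 with a catalytic amount of 1-(2-methylphenyl)-3,3-diphenyltetrahydro-1H,3H-pyrrolo[1,2-c][1,3,2]oxazaborole activated by HN(SO2CF3)2, using the (S) or (R) enantiomer that reinforces the substrate bias as found in a small trial; this should give the triisopropylsilyl cycloadduct F2. F2 is taken through its tosylhydrazone F3 and catecholborane reduction to the C20-methyl enol ether F4 as in steps 11 and 12. F4 with TBAF/MeI as in step 13 comes back to the route at 21.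

Step 13. The strongly basic ammonium enolate may take a proton instead of a methyl group (from the γ-positions of the enoate or from traces of water), may be O-methylated, and may isomerise the (Z)-enoate. The fallback sets out from 20. Et2Zn/CH2I2 in CH2Cl2 at 0 °C should cyclopropanate the electron-rich silyl enol ether in preference to the hindered exocyclic alkene and the electron-poor enoate (Simmons–Smith reaction), giving the siloxycyclopropane F5. Acid-promoted ring opening (dilute HCl in MeOH, rt) cleaves the bond to the new CH2, turns it into the second C4 methyl, and comes back to the route at 21.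

Step 2. Ozone may also cleave the 1,1-disubstituted alkene (over-oxidation), or the ketone may be acetalised as well. The fallback sets out from 4. mCPBA (1.0 equiv, CH2Cl2, 0 °C) should epoxidise only the trisubstituted ring alkene to the epoxide F6, H5IO6 in THF/H2O cleaves it to the keto aldehyde 5, and acetalisation as in step 2 comes back to the route at 6.

**Further compounds**

F1 | step 10 | methyl (2Z,6R,10E)-3,11-dimethyl-7-methylidene-6-(3-oxoprop-1-en-2-yl)-12-{[tri(propan-2-yl)silyl]oxy}trideca-2,10,12-trienoate | COC(=O)/C=C(/C)CC[C@@H](C(=C)C=O)C(=C)CC/C=C(\C)C(=C)O[Si](C(C)C)(C(C)C)C(C)C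
F2 | step 10 | methyl (2Z)-5-[(1R,4aR,8aR)-8a-formyl-5-methyl-2-methylidene-6-{[tri(propan-2-yl)silyl]oxy}-1,2,3,4,4a,7,8,8a-octahydronaphthalen-1-yl]-3-methylpent-2-enoate | COC(=O)/C=C(/C)CC[C@@H]1C(=C)CC[C@@H]2C(C)=C(O[Si](C(C)C)(C(C)C)C(C)C)CC[C@@]12C=O
F3 | step 10 | (E)-4-methylbenzenesulfonylhydrazone of F2, (1R,4aS,8aR) | COC(=O)/C=C(/C)CC[C@@H]1C(=C)CC[C@@H]2C(C)=C(O[Si](C(C)C)(C(C)C)C(C)C)CC[C@@]12/C=N/NS(=O)(=O)c3ccc(C)cc3
F4 | step 10 | methyl (2Z)-5-[(1R,4aS,8aS)-5,8a-dimethyl-2-methylidene-6-{[tri(propan-2-yl)silyl]oxy}-1,2,3,4,4a,7,8,8a-octahydronaphthalen-1-yl]-3-methylpent-2-enoate | COC(=O)/C=C(/C)CC[C@@H]1C(=C)CC[C@@H]2C(C)=C(O[Si](C(C)C)(C(C)C)C(C)C)CC[C@@]12C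
F5 | step 13 | methyl (2Z)-5-[1a-{[tert-butyl(dimethyl)silyl]oxy}-3a,7b-dimethyl-5-methylidenedecahydro-1H-cyclopropa[a]naphthalen-4-yl]-3-methylpent-2-enoate, CH2 drawn on the face opposite the C10 methyl (either face leads to 21), other centres as in 20 | COC(=O)/C=C(/C)CC[C@@H]1C(=C)CC[C@@H]2[C@@]3(C)C[C@@]3(O[Si](C)(C)C(C)(C)C)CC[C@@]12C
F6 | step 2 | tert-butyl(dimethyl)({4-[(4S)-1-methyl-7-oxabicyclo[4.1.0]heptan-4-yl]pent-4-en-1-yl}oxy)silane, mixture at the two oxirane carbons | CC12OC1C[C@H](CC2)C(=C)CCCO[Si](C)(C)C(C)(C)C
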